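**Strategy**

The route rests on cutting both C–O bonds of the peroxide. In the 1,2-dioxane ring, O1–O2 is flanked by C3 (lactone CH–O) and C6 (quaternary, side chain); these carbons have a 1,4 relationship through C4–C5 and each can be traced back to a carbonyl group. Hydrogen peroxide is therefore condensed with (S)-2-hydroxy-2-methyl-4-oxopentanal, whose aldehyde becomes C3, whose methyl ketone becomes C6 and whose tertiary carbinol is already C4; in acidic methanol one operation makes both C–OO bonds and closes the ring as its 3,6-dimethoxy bis-peroxyketal. The methoxy groups are later exchanged under Lewis acid, at C6 for the triene chain and at C3 for the acetate arm of the lactone.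

Key step: step 4

Remark: ring atoms are numbered as in 1,2-dioxane (O1, O2, C3–C6) and side-chain carbons C1'–C10' from C6; anomeric peroxyketal centres are carried as mixtures (one anomer drawn) and the silicon-bearing carbon of the silanes is racemic, because all these centres are ionised or become sp2 later.

**Route**

Step 1
Reactants: 1 (R)-2-methylglycidol; 2 isopropenylmagnesium bromide
Product: 3 (S)-2,4-dimethylpent-4-ene-1,2-diol
Conditions: 2 (2.5 equiv), CuI (10 mol%), THF, −30 → 0 °C; aq. NH4Cl
Reagents that add atoms: none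
Why: Copper-catalysed Grignard opening of the epoxide (SN2) can occur only at the unsubstituted ring CH2, so the quaternary carbinol centre is not touched and its configuration is carried over (the descriptor changes from R to S by priority only, and a Payne shift of the alkoxide is degenerate here).

Step 2
Reactants: 3 (S)-2,4-dimethylpent-4-ene-1,2-diol
Product: 4 (S)-2-hydroxy-2,4-dimethylpent-4-enal
Conditions: SO3·pyridine, DMSO, i-Pr2NEt, CH2Cl2, 0 °C
Reagents that add atoms: none
Why: Parikh–Doering (activated-DMSO) oxidation converts the primary alcohol into the aldehyde, while the tertiary alcohol cannot be oxidised, this oxidant does not cleave glycols, and the quaternary α-carbon cannot epimerise.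

Step 3
Reactants: 4 (S)-2-hydroxy-2,4-dimethylpent-4-enal
Product: 6 (S)-2-hydroxy-2-methyl-4-oxopentanal, via secondary ozonide 5 (not isolated)
Conditions: O3, CH2Cl2, −78 °C; PPh3 (1.0 equiv), −78 °C → rt; short silica plug, used at once
Reagents that add atoms: ozone, O=[O+][O-]
Why: Ozonolysis (Criegee mechanism) of the 1,1-disubstituted alkene with reductive work-up should unmask the methyl ketone and release formaldehyde, the aldehyde and tertiary alcohol being inert to ozone at −78 °C, so the sensitive keto aldehyde appears only after all organometallic and oxidation steps are past.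

Step 4
Reactants: 6 (S)-2-hydroxy-2-methyl-4-oxopentanal; 7 hydrogen peroxide
Product: 10 (4S)-3,6-dimethoxy-4,6-dimethyl-1,2-dioxan-4-ol, via aldehyde perhydrate 8 (not isolated), via dioxane-3,4,6-triol 9 (not isolated)
Conditions: 50% aq. H2O2 (1.5 equiv), H2SO4 (cat.), MeOH (0.1 M), 0 °C → rt; NaHCO3
Reagents that add atoms: methanol, CO
Why: The aldehyde, the more electrophilic carbonyl, should take up H2O2 first to give perhydrate 8, whose hydroperoxy oxygen then closes onto the C6 ketone to the cyclic bis-hemiperketal 9; under the acid each anomeric hydroxyl leaves as water and methanol captures the resulting peroxycarbenium ion, giving 10. The closest known reaction type is the acid-catalysed condensation of hydrogen peroxide with 1,3-, 1,4- and 1,5-dicarbonyl compounds to cyclic peroxy(hemi)ketals, with O-alkylation when run in an alcohol. The single ring formed, the 1,2-dioxane, closes in the 6-exo-trig mode. The two new centres C3 and C6 are anomeric, equilibrate under the acid and are left uncontrolled because both are ionised again in steps 10 and 11, while the quaternary, non-enolisable C4 keeps its S configuration. The selectivity required is constitutional, the monomeric six-membered ring against open-chain, dimeric or geminal bis-hydroperoxide products; it is secured by the 1,4 spacing of the carbonyls, the gem-disubstituted C4 (Thorpe–Ingold effect), moderate dilution and near-stoichiometric peroxide in a large excess of methanol.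

Step 5
Reactants: 10 (4S)-3,6-dimethoxy-4,6-dimethyl-1,2-dioxan-4-ol
Product: 11 {[(4S)-3,6-dimethoxy-4,6-dimethyl-1,2-dioxan-4-yl]oxy}trimethylsilane
Conditions: N-(trimethylsilyl)imidazole, CH2Cl2, rt
Reagents that add atoms: N-(trimethylsilyl)imidazole, C[Si](C)(C)n1ccnc1
Why: Silyl transfer from the N-silylimidazole silylates the hindered tertiary alcohol under neutral, non-Lewis-acidic conditions that leave both peroxyketal centres and the O–O bond intact, so that no protic acid is released in the Lewis acid steps that follow.

Step 6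
Reactants: 12 (chloromethyl)trimethylsilane; 13 allyl bromide
Product: 15 (1-chlorobut-3-en-1-yl)trimethylsilane (racemic), via lithiated chloromethylsilane 14 (not isolated)
Conditions: s-BuLi, TMEDA, THF, −78 °C; then 13, −78 → −20 °C
Reagents that add atoms: none
Why: α-Lithiation of the chloromethylsilane gives a carbanion stabilised by silicon and chlorine that is alkylated (SN2) by the allylic bromide at low temperature; the new centre is racemic, which is harmless because it becomes sp2 in step 10.

Step 7
Reactants: 16 2-methylbut-1-en-3-yne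
Product: 18 (E)-1-iodo-3-methylbuta-1,3-diene, via dienylzirconocene chloride 17 (not isolated)
Conditions: Cp2Zr(H)Cl, CH2Cl2, rt; then I2, 0 °C; used as a solution
Reagents that add atoms: iodine, II
Why: Hydrozirconation of the terminal alkyne (faster than that of the 1,1-disubstituted alkene) is a syn addition placing zirconium on the terminal carbon, and iodinolysis of the C–Zr bond with retention should give the E iodide.

Step 8
Reactants: 15 (1-chlorobut-3-en-1-yl)trimethylsilane; 18 (E)-1-iodo-3-methylbuta-1,3-diene
Product: 20 trimethyl[(5E)-7-methylocta-1,5,7-trien-4-yl]silane (racemic), via α-silyl Grignard reagent 19 (not isolated)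
Conditions: Mg, THF, reflux; then 18, PdCl2(dppf) (3 mol%), THF, 0 °C → rt
Reagents that add atoms: none
Why: Kumada–Corriu coupling of an α-silylalkyl Grignard reagent with an alkenyl halide is an established way to α-substituted allylsilanes, the bidentate dppf ligand favouring reductive elimination over β-hydride elimination and the E geometry of the iodide being retained.

Step 9
Reactants: 20 trimethyl[(5E)-7-methylocta-1,5,7-trien-4-yl]silane; 21 (E)-β-bromostyrene
Product: 23 trimethyl[(3E,9E)-2-methyl-10-phenyldeca-1,3,9-trien-5-yl]silane (racemic), via B-alkyl-9-BBN 22 (not isolated)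
Conditions: 9-BBN-H (1.0 equiv), THF, 0 °C → rt; then 21, PdCl2(dppf) (3 mol%), aq. K3PO4, THF/DMF, rt
Reagents that add atoms: none
Why: 9-BBN adds anti-Markovnikov to the isolated monosubstituted alkene faster than to the conjugated diene, and the B-alkyl Suzuki–Miyaura coupling then joins the primary alkylborane to the alkenyl bromide with retention of its E geometry while the allylic C–Si bond is inert to Pd(0) and base.

Step 10
Reactants: 11 {[(4S)-3,6-dimethoxy-4,6-dimethyl-1,2-dioxan-4-yl]oxy}trimethylsilane; 23 trimethyl[(3E,9E)-2-methyl-10-phenyldeca-1,3,9-trien-5-yl]silane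
Product: 24 {[(4S,6R)-3-methoxy-4,6-dimethyl-6-[(2E,4E,9E)-2-methyl-10-phenyldeca-2,4,9-trien-1-yl]-1,2-dioxan-4-yl]oxy}trimethylsilane (C3 anomers)
Conditions: 23 (1.5 equiv), SnCl4 (1.0 equiv), CH2Cl2, −78 °C; Et3N, aq. NaHCO3
Reagents that add atoms: none
Why: In this Hosomi–Sakurai-type substitution the Lewis acid removes the methoxy group of the tertiary C6 ketal (the secondary C3 acetal, flanked by the C4 oxygen, ionises far more slowly) and the peroxycarbenium ion is captured by the terminal CH2 of the pentadienylsilane (vinylogous SE2') with loss of silicon, C2'=C3' forming E from the s-trans diene and C4'=C5' forming E from the conformer with hydrogen eclipsing, while axial attack on the half-chair with the C4 methyl pseudoequatorial puts the new C–C bond trans to that methyl and cis to the C4 oxygen (6R).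

Step 11
Reactants: 24 {[(4S,6R)-3-methoxy-4,6-dimethyl-6-[(2E,4E,9E)-2-methyl-10-phenyldeca-2,4,9-trien-1-yl]-1,2-dioxan-4-yl]oxy}trimethylsilane; 25 1-(tert-butyldimethylsilyloxy)-1-methoxyethene
Product: 26 methyl 2-[(3S,4S,6R)-4,6-dimethyl-6-[(2E,4E,9E)-2-methyl-10-phenyldeca-2,4,9-trien-1-yl]-4-(trimethylsilyloxy)-1,2-dioxan-3-yl]acetate
Conditions: 25 (2 equiv), TiCl4 (1.1 equiv), CH2Cl2, −78 °C; aq. NaHCO3
Reagents that add atoms: none
Why: This is a Mukaiyama-type addition of a silyl ketene acetal to the peroxycarbenium ion formed from the remaining C3 methyl peroxyacetal, a reaction known for 3-alkoxy-1,2-dioxolanes and -dioxanes; the nucleophile is expected anti to the pseudoaxial C4 methyl when the C4–O bond lies in the plane of the cation (the usual placement of an alkoxy group next to a six-membered oxocarbenium ion), which puts CH2CO2Me cis to the C4 oxygen (3S), although this control is not secure and heads the risk list.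

Step 12
Reactants: 26 methyl 2-[(3S,4S,6R)-4,6-dimethyl-6-[(2E,4E,9E)-2-methyl-10-phenyldeca-2,4,9-trien-1-yl]-4-(trimethylsilyloxy)-1,2-dioxan-3-yl]acetate
Product: 28 plakortolide H, via hydroxy ester 27 (not isolated)
Conditions: PPTS, MeOH, rt; concentrate; CSA (cat.), CH2Cl2, rt
Reagents that add atoms: none
Why: Acid-catalysed methanolysis removes the tertiary trimethylsilyl ether and the freed hydroxyl, held cis to the CH2CO2Me arm, closes the γ-lactone by intramolecular transesterification (5-exo-trig) without touching any stereocentre or the peroxide.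

**Compound list**

1 | (R)-2-methylglycidol | OC[C@]1(C)CO1 | starting material
2 | isopropenylmagnesium bromide | C=C(C)[Mg]Br | starting material
3 | (S)-2,4-dimethylpent-4-ene-1,2-diol | C=C(C)C[C@](C)(O)CO | intermediate
4 | (S)-2-hydroxy-2,4-dimethylpent-4-enal | C=C(C)C[C@](C)(O)C=O | intermediate
5 | (2S)-2-hydroxy-2-methyl-3-(3-methyl-1,2,4-trioxolan-3-yl)propanal (secondary ozonide) | CC1(OCOO1)C[C@](C)(O)C=O | intermediate
6 | (S)-2-hydroxy-2-methyl-4-oxopentanal | CC(=O)C[C@](C)(O)C=O | intermediate
7 | hydrogen peroxide | OO | starting material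
8 | (4S)-5-hydroperoxy-4,5-dihydroxy-4-methylpentan-2-one (aldehyde perhydrate) | CC(=O)C[C@](C)(O)C(O)OO | intermediate
9 | (4S)-4,6-dimethyl-1,2-dioxane-3,4,6-triol (one anomer drawn) | O[C@]1(C)C[C@](C)(O)[C@@H](O)OO1 | intermediate
10 | (4S)-3,6-dimethoxy-4,6-dimethyl-1,2-dioxan-4-ol (one anomer drawn) | CO[C@]1(C)C[C@](C)(O)[C@@H](OC)OO1 | intermediate
11 | {[(4S)-3,6-dimethoxy-4,6-dimethyl-1,2-dioxan-4-yl]oxy}trimethylsilane (one anomer drawn) | CO[C@]1(C)C[C@](C)(O[Si](C)(C)C)[C@@H](OC)OO1 | intermediate
12 | (chloromethyl)trimethylsilane | C[Si](C)(C)CCl | starting material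
13 | allyl bromide | C=CCBr | starting material
14 | [chloro(trimethylsilyl)methyl]lithium | [Li]C(Cl)[Si](C)(C)C | intermediate
15 | (1-chlorobut-3-en-1-yl)trimethylsilane (racemic) | C=CCC(Cl)[Si](C)(C)C | intermediate
16 | 2-methylbut-1-en-3-yne | C=C(C)C#C | starting material
17 | chlorobis(cyclopentadienyl)[(1E)-3-methylbuta-1,3-dien-1-yl]zirconium | C=C(C)/C=C/[Zr](Cl)(C1C=CC=C1)C1C=CC=C1 | intermediate
18 | (E)-1-iodo-3-methylbuta-1,3-diene | C=C(C)/C=C/I | intermediate
19 | chloro[1-(trimethylsilyl)but-3-en-1-yl]magnesium | C=CCC([Mg]Cl)[Si](C)(C)C | intermediate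
20 | trimethyl[(5E)-7-methylocta-1,5,7-trien-4-yl]silane (racemic) | C=C(C)/C=C/C([Si](C)(C)C)CC=C | intermediate
21 | (E)-β-bromostyrene | Br/C=C/c1ccccc1 | starting material
22 | 9-[(5E)-7-methyl-4-(trimethylsilyl)octa-5,7-dien-1-yl]-9-borabicyclo[3.3.1]nonane | C=C(C)/C=C/C([Si](C)(C)C)CCCB1C2CCCC1CCC2 | intermediate
23 | trimethyl[(3E,9E)-2-methyl-10-phenyldeca-1,3,9-trien-5-yl]silane (racemic) | C=C(C)/C=C/C([Si](C)(C)C)CCC/C=C/c1ccccc1 | intermediate
24 | {[(4S,6R)-3-methoxy-4,6-dimethyl-6-[(2E,4E,9E)-2-methyl-10-phenyldeca-2,4,9-trien-1-yl]-1,2-dioxan-4-yl]oxy}trimethylsilane (one C3 anomer drawn) | C/C(=C\C=C\CCC/C=C/c1ccccc1)C[C@]1(C)C[C@](C)(O[Si](C)(C)C)[C@@H](OC)OO1 | intermediate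
25 | 1-(tert-butyldimethylsilyloxy)-1-methoxyethene | C=C(OC)O[Si](C)(C)C(C)(C)C | starting material
26 | methyl 2-[(3S,4S,6R)-4,6-dimethyl-6-[(2E,4E,9E)-2-methyl-10-phenyldeca-2,4,9-trien-1-yl]-4-(trimethylsilyloxy)-1,2-dioxan-3-yl]acetate | C/C(=C\C=C\CCC/C=C/c1ccccc1)C[C@]1(C)C[C@](C)(O[Si](C)(C)C)[C@H](CC(=O)OC)OO1 | intermediate
27 | methyl 2-[(3S,4S,6R)-4-hydroxy-4,6-dimethyl-6-[(2E,4E,9E)-2-methyl-10-phenyldeca-2,4,9-trien-1-yl]-1,2-dioxan-3-yl]acetate | C/C(=C\C=C\CCC/C=C/c1ccccc1)C[C@]1(C)C[C@](C)(O)[C@H](CC(=O)OC)OO1 | intermediate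
28 | plakortolide H (γ-lactone cis-fused across C3–C4 of the 1,2-dioxane; C3 S, C4 S, C6 R; all-E side chain) | C/C(=C\C=C\CCC/C=C/c1ccccc1)C[C@]1(C)C[C@]2(C)OC(=O)C[C@@H]2OO1 | target

**Step count and risks**

Total step count: 12. Longest linear sequence: 8 steps (1–5, then 10–12); the side-chain branch (steps 6–9) joins at step 10.

Most likely to fail, step 11. Ionisation at the deactivated C3 acetal may be slow or take the wrong course: cleavage of the ring C3–O2 bond gives a methoxy-stabilised oxocarbenium ion and hence ring-opened adducts. Facial control may also be lost, because the alternative half-chair, which avoids the 1,3-diaxial methyl–methyl contact, delivers the nucleophile trans to the C4 oxygen. The fallback sets out from 24 and comes back at 28, and it fixes C3 by ring closure instead of by facial attack. Dilute aqueous acid (0.5 M HCl, THF, 0 °C) should hydrolyse the C3 methyl acetal, using the same ring-opening ionisation productively, together with the silyl ether, to give the peroxy lactol (4S,6R)-4,6-dimethyl-6-[(2E,4E,9E)-2-methyl-10-phenyldeca-2,4,9-trien-1-yl]-1,2-dioxane-3,4-diol F1, the ring tautomer of the hydroperoxy hydroxy aldehyde. A Z-selective Horner–Wadsworth–Emmons reaction on its open form (methyl bis(2,2,2-trifluoroethyl)phosphonoacetate, KHMDS, 18-crown-6, THF, −78 °C) should give methyl (2Z,4S,6R,8E,10E,15E)-6-hydroperoxy-4-hydroxy-4,6,8-trimethyl-16-phenylhexadeca-2,8,10,15-tetraenoate F2. This lactonises onto the C4 hydroxyl to the hydroperoxy butenolide (5S)-5-[(2R,4E,6E,11E)-2-hydroperoxy-2,4-dimethyl-12-phenyldodeca-4,6,11-trien-1-yl]-5-methylfuran-2(5H)-one F3. Et2NH in CF3CH2OH then closes the dioxane by intramolecular conjugate addition of the hydroperoxide, known for this ring system, and for geometric reasons this can give only the cis-fused lactone 28.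

Second, step 4. Intermolecular peroxide formation (open-chain or dimeric perketals, geminal bis-hydroperoxide) may outrun the ring closure. Acid may also dehydrate or retro-aldolise the β-hydroxy ketone, or cleave the perhydrate of the α-hydroxy aldehyde oxidatively. The fallback sets out from 4, replaces steps 3 and 4, and comes back at 10; it takes the C6–OO bond from ozone. Ozonolysis of 4 in CH2Cl2/MeOH at −78 °C without reductive work-up should give formaldehyde and the ketone oxide, which methanol traps as (2S)-4-hydroperoxy-2-hydroxy-4-methoxy-2-methylpentanal F4. Its hydroperoxy group adds to the aldehyde to give the peroxy lactol (4S)-6-methoxy-4,6-dimethyl-1,2-dioxane-3,4-diol F5. TsOH (cat.) in MeOH then exchanges the C3 hydroxyl for methoxy to give 10.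

Third, step 10. The fully elaborated silane 23 may be consumed by protodesilylation or by cationic reactions at its styrene end faster than it captures the hindered tertiary cation. Attack through an internal carbon and erosion of E geometry are further losses. The fallback sets out from 11 (with the two-step silane 20 in excess) and comes back at 24; the styrene end is attached afterwards under neutral conditions. SnCl4-mediated coupling of 11 with 20 should give {[(4S,6R)-3-methoxy-4,6-dimethyl-6-[(2E,4E)-2-methylocta-2,4,7-trien-1-yl]-1,2-dioxan-4-yl]oxy}trimethylsilane F6. 9-BBN, which tolerates dialkyl peroxides, should add to its terminal vinyl group only, giving the B-alkyl-9-BBN derivative {[(4S,6R)-6-[(2E,4E)-8-(9-borabicyclo[3.3.1]nonan-9-yl)-2-methylocta-2,4-dien-1-yl]-3-methoxy-4,6-dimethyl-1,2-dioxan-4-yl]oxy}trimethylsilane F7. Suzuki–Miyaura coupling of F7 with 21 (PdCl2(dppf), aq. K3PO4, rt) then gives 24.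

**Further compounds**

F1 | step 11 | (4S,6R)-4,6-dimethyl-6-[(2E,4E,9E)-2-methyl-10-phenyldeca-2,4,9-trien-1-yl]-1,2-dioxane-3,4-diol (C3 anomers) | C/C(=C\C=C\CCC/C=C/c1ccccc1)C[C@]1(C)C[C@](C)(O)C(O)OO1
F2 | step 11 | methyl (2Z,4S,6R,8E,10E,15E)-6-hydroperoxy-4-hydroxy-4,6,8-trimethyl-16-phenylhexadeca-2,8,10,15-tetraenoate | C/C(=C\C=C\CCC/C=C/c1ccccc1)C[C@@](C)(OO)C[C@](C)(O)/C=C\C(=O)OC
F3 | step 11 | (5S)-5-[(2R,4E,6E,11E)-2-hydroperoxy-2,4-dimethyl-12-phenyldodeca-4,6,11-trien-1-yl]-5-methylfuran-2(5H)-one | C/C(=C\C=C\CCC/C=C/c1ccccc1)C[C@@](C)(OO)C[C@]1(C)OC(=O)C=C1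
F4 | step 4 | (2S)-4-hydroperoxy-2-hydroxy-4-methoxy-2-methylpentanal | COC(C)(OO)C[C@](C)(O)C=O
F5 | step 4 | (4S)-6-methoxy-4,6-dimethyl-1,2-dioxane-3,4-diol (one anomer drawn) | CO[C@]1(C)C[C@](C)(O)[C@@H](O)OO1
F6 | step 10 | {[(4S,6R)-3-methoxy-4,6-dimethyl-6-[(2E,4E)-2-methylocta-2,4,7-trien-1-yl]-1,2-dioxan-4-yl]oxy}trimethylsilane (one C3 anomer drawn) | C/C(=C\C=C\CC=C)C[C@]1(C)C[C@](C)(O[Si](C)(C)C)[C@@H](OC)OO1
F7 | step 10 | {[(4S,6R)-6-[(2E,4E)-8-(9-borabicyclo[3.3.1]nonan-9-yl)-2-methylocta-2,4-dien-1-yl]-3-methoxy-4,6-dimethyl-1,2-dioxan-4-yl]oxy}trimethylsilane (one C3 anomer drawn) | C/C(=C\C=C\CCCB1C2CCCC1CCC2)C[C@]1(C)C[C@](C)(O[Si](C)(C)C)[C@@H](OC)OO1
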